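**Assumptions:** The target has no stereocenters and is achiral, so no enantiomer control is needed. Reagents are not numbered; they are given by name and SMILES in each step. Atraric acid and 3-methoxy-5-methylphenol are taken as commercial.

## Retrosynthesis
- Squamatic acid is a depside: an aryl ester joins a 2-hydroxy-4-methoxy-6-methylisophthalic acid unit (ring A) to the 4-OH of β-orcinol carboxylic acid (ring B).
- Both benzene rings already exist in the starting materials, so no ring is formed. The ester bond is made first, and the ring A carboxyl at C3 is installed last.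
- Disconnect C3-CO2H to a C3-CHO, which comes from ortho-formylation of the ring A 2-OH of a simple depside.
- Disconnect the ester to 2-benzyloxy-4-methoxy-6-methylbenzoic acid and benzyl 2,4-dihydroxy-3,6-dimethylbenzoate. The chelated, hindered 2-OH of ring B makes the coupling selective for the 4-OH.
- Benzyl groups are used so that one hydrogenolysis frees the ring B acid and the ring A phenol without cleaving the depside bond.

## Route

**Step 1**
Reactants: 1 (3-methoxy-5-methylphenol)
Product: 2 (2-hydroxy-4-methoxy-6-methylbenzaldehyde)
Conditions: MgCl2, Et3N, (CH2O)n, MeCN, reflux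
Reagents that add atoms: paraformaldehyde, C=O
Why: Mg-phenoxide-directed ortho-formylation (Casnati–Skattebøl) goes to the ortho position that is para to OMe, giving the 2-hydroxy-4-methoxy-6-methyl pattern.

**Step 2**
Reactants: 2
Product: 3 (2-(benzyloxy)-4-methoxy-6-methylbenzaldehyde)
Conditions: BnBr, K2CO3, DMF, 60 °C
Reagents that add atoms: benzyl bromide, BrCc1ccccc1
Why: Williamson O-benzylation of the phenol masks it, so it cannot self-esterify in the coupling step.

**Step 3**
Reactants: 3
Product: 4 (2-(benzyloxy)-4-methoxy-6-methylbenzoic acid)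
Conditions: NaClO2, NaH2PO4, 2-methyl-2-butene, t-BuOH/H2O, rt
Reagents that add atoms: sodium chlorite, O=Cl[O-].[Na+]
Why: Pinnick oxidation converts the aldehyde to the acid. Excess alkene scavenges HOCl so the electron-rich ring is not chlorinated.

**Step 4**
Reactants: 5 (atraric acid, methyl 2,4-dihydroxy-3,6-dimethylbenzoate)
Product: 6 (2,4-dihydroxy-3,6-dimethylbenzoic acid)
Conditions: KOH, MeOH/H2O, reflux, N2; then 2 M HCl, 0 °C
Reagents that add atoms: water, O; potassium hydroxide, [K+].[OH-]
Why: Saponification of the hindered methyl ester (BAc2). The acid is isolated cold to avoid decarboxylation.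

**Step 5**
Reactants: 6
Product: 7 (benzyl 2,4-dihydroxy-3,6-dimethylbenzoate)
Conditions: BnBr, NaHCO3, DMF, rt
Reagents that add atoms: benzyl bromide, BrCc1ccccc1
Why: Bicarbonate deprotonates only the carboxylic acid, so O-alkylation gives the benzyl ester and leaves both phenols free.

**Step 6**
Reactants: 4 (2-(benzyloxy)-4-methoxy-6-methylbenzoic acid) and 7 (benzyl 2,4-dihydroxy-3,6-dimethylbenzoate)
Product: 8 (benzyl 4-[2-(benzyloxy)-4-methoxy-6-methylbenzoyloxy]-2-hydroxy-3,6-dimethylbenzoate)
Conditions: (COCl)2, cat. DMF, CH2Cl2, 0 °C to rt, then evaporate; add 7, pyridine, DMAP, CH2Cl2, 0 °C to rt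
Reagents that add atoms: none (the acid chloride is formed in situ and its Cl is lost)
Why: Acylation of a phenol with an acid chloride. The 2-OH of 7 is hydrogen-bonded to the ester C=O and flanked by Me and CO2Bn, so only the 4-OH is acylated.

**Step 7**
Reactants: 8
Product: 9 (2-hydroxy-4-methoxy-6-methylbenzoate ester of 2,4-dihydroxy-3,6-dimethylbenzoic acid, with free CO2H and ring A 2-OH)
Conditions: H2 (1 atm), 10% Pd/C, THF/EtOAc, rt
Reagents that add atoms: none (hydrogen only)
Why: Hydrogenolysis removes the benzyl ether and the benzyl ester together (toluene is lost). The aryl ester, aryl methyl ether and ring methyls are untouched.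

**Step 8**
Reactants: 9
Product: 10 (3-formyl depside: COc1cc(C)c(C(=O)Oc2cc(C)c(C(=O)O)c(O)c2C)c(O)c1C=O)
Conditions: MgCl2 (3 equiv), Et3N (6 equiv), (CH2O)n, MeCN, 60–70 °C
Reagents that add atoms: paraformaldehyde, C=O
Why: Mg-chelated ortho-formylation goes to the only free position ortho to the ring A 2-OH, which is C3 because C1 carries the ester. Ring B's free OH has both ortho positions blocked, and its 4-O is acylated, so nothing else reacts.

**Step 9**
Reactants: 10
Product: 11 (squamatic acid)
Conditions: NaClO2, NaH2PO4, 2-methyl-2-butene, t-BuOH/H2O, rt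
Reagents that add atoms: sodium chlorite, O=Cl[O-].[Na+]
Why: Pinnick oxidation of the salicylaldehyde to the carboxylic acid under mild, buffered conditions that leave the aryl ester intact.

## Compound list
1 | 3-methoxy-5-methylphenol | COc1cc(C)cc(O)c1 | starting material
2 | 2-hydroxy-4-methoxy-6-methylbenzaldehyde | COc1cc(C)c(C=O)c(O)c1 | intermediate
3 | 2-(benzyloxy)-4-methoxy-6-methylbenzaldehyde | COc1cc(C)c(C=O)c(OCc2ccccc2)c1 | intermediate
4 | 2-(benzyloxy)-4-methoxy-6-methylbenzoic acid | COc1cc(C)c(C(=O)O)c(OCc2ccccc2)c1 | intermediate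
5 | atraric acid (methyl 2,4-dihydroxy-3,6-dimethylbenzoate) | COC(=O)c1c(C)cc(O)c(C)c1O | starting material
6 | 2,4-dihydroxy-3,6-dimethylbenzoic acid | Cc1cc(O)c(C)c(O)c1C(=O)O | intermediate
7 | benzyl 2,4-dihydroxy-3,6-dimethylbenzoate | Cc1cc(O)c(C)c(O)c1C(=O)OCc1ccccc1 | intermediate
8 | benzyl-protected depside | COc1cc(C)c(C(=O)Oc2cc(C)c(C(=O)OCc3ccccc3)c(O)c2C)c(OCc2ccccc2)c1 | intermediate
9 | deformyl depside (free CO2H and ring A OH) | COc1cc(C)c(C(=O)Oc2cc(C)c(C(=O)O)c(O)c2C)c(O)c1 | intermediate
10 | 3-formyl depside | COc1cc(C)c(C(=O)Oc2cc(C)c(C(=O)O)c(O)c2C)c(O)c1C=O | intermediate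
11 | squamatic acid (achiral, no stereocenters) | COc1cc(C)c(C(=O)Oc2cc(C)c(C(=O)O)c(O)c2C)c(O)c1C(=O)O | target

## Totals
- Total steps: 9.
- Longest linear sequence: 7 steps (1 → 2 → 3 → 4 → 8 → 9 → 10 → 11, that is steps 1, 2, 3, 6, 7, 8, 9).

## Three steps most likely to fail
1. **Step 8 (formylation of the free-acid depside).** The risks are depside cleavage by Mg or amine, and poor conversion with a free CO2H present.
   - Fallback: pre-install the CHO on ring A. Prepare 3-formyl-2-hydroxy-4-methoxy-6-methylbenzoic acid via benzyl 2-hydroxy-4-methoxy-6-methylbenzoate, Mg-formylation and hydrogenolysis. Its 2-OH is doubly chelated and needs no protection. Couple it with 7 through the acid chloride, then hydrogenolyse the ring B benzyl ester and run the Pinnick oxidation.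
2. **Step 6 (hindered coupling and 4-OH versus 2-OH selectivity).** The 2,6-disubstituted acid chloride is slow to react, and some 2-O-acylation is possible.
   - Fallback: use atranol (2,4-dihydroxy-3,6-dimethylbenzaldehyde) as the ring B partner. The CHO makes the 2-OH more strongly chelated and the 4-OH more acidic. The ring B aldehyde is then oxidised in the final Pinnick step, which replaces steps 4–5.
3. **Step 4 (hydrolysis of the hindered atraric ester).** Incomplete hydrolysis or decarboxylation of the β-resorcylic acid can occur.
   - Fallback: skip hydrolysis. Make ring B acid 6 directly by Kolbe–Schmitt carboxylation of 2,5-dimethylresorcinol (CO2, KHCO3, heat), then benzylate as in Step 5.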